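**Direct plan and its weak points**

A direct plan would build the furanone first: a 5-aryl-3(2H)-furanone A1 would be C-acylated with a methoxyacetyl unit and silylated to the 3-silyloxyfuran A2, A2 would be added to dimethyl 2-oxopropanedioate A3 (Mukaiyama aldol) to give the adduct A4, and a Dieckmann condensation would close the carbocycle to the enol A5, followed by O-methylation and desilylation.
- The aldol addition that creates the spiro carbon C5 would give A4 as a racemate, so one enantiomer would have to be separated on a chiral phase in mid-route, with loss of half the material.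
- The Dieckmann ring closure would have to choose between two diastereotopic ester groups on a crowded carbon whose neighbours invite retro-aldol cleavage, so the configuration of C6 would rest on an unproven preference.
- The O-methylation of the unsymmetrical enol A5 could fall on either oxygen of the 2-methoxy-1,3-dione, and three silyl or benzyl groups would be put on and taken off without building anything.

**Retrosynthetic overview of the new route**

1. Feature used: in ring B (C5–C9) the carbinol carbon C6 carries OH and CO2Me and sits next to the spiro atom C5, the mark of a benzilic ester ring contraction. Ring B plus the ester carbon are therefore taken from one six-membered ring, the fully oxygenated benzene ring of a flavonoid-type 1,3-diketone.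
2. Key disconnection: contraction of the racemic 1-oxaspiro[4.5]decadienetetrone 7 with methanol, which cleaves C5–C(ester), forms C5–C6 and sets C5 and C6 together under a chiral amine–squaramide catalyst through a ring-opened intermediate without a stereocentre.
3. Ring order: the carbocycle is present from the start (arene 3); the furanone ring A is closed second by O1–C5 bond formation (trivalent iodine spirocyclisation of hydroxyquinone 6); the contraction to the five-membered ring B comes last.
4. Weak steps avoided by design: no resolution (the spiro centre of 7 is erased and set anew), no choice between two ester groups (only one carboxyl carbon ever exists), no regiochemical O-methylation (both enol methyl ethers are methoxy groups of 3), and a single protecting group.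

Key step: step 5

Assumption: 1-(2-hydroxy-3,4,5,6-tetramethoxyphenyl)ethan-1-one (3), the ketone used for the polymethoxyflavones of the tangeretin group, is taken as a catalogue compound.

**Route**

Step 1
Reactants: 1 methyl 4-hydroxybenzoate
Product: 2 methyl 4-[tri(propan-2-yl)silyloxy]benzoate
Conditions: i-Pr3SiCl, imidazole, DMF, rt
Reagents that add atoms: chlorotri(propan-2-yl)silane, CC(C)[Si](Cl)(C(C)C)C(C)C
Why: Imidazole-promoted O-silylation masks the phenol, the only group of the benzoate that would interfere with the base of step 2 and the oxidants of steps 3 and 4; no stereocentre is involved.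

Step 2
Reactants: 3 1-(2-hydroxy-3,4,5,6-tetramethoxyphenyl)ethan-1-one; 2 methyl 4-[tri(propan-2-yl)silyloxy]benzoate
Product: 4 1-(2-hydroxy-3,4,5,6-tetramethoxyphenyl)-3-{4-[tri(propan-2-yl)silyloxy]phenyl}propane-1,3-dione
Conditions: LiN(SiMe3)2 (3.5 equiv), THF, −78 → 0 °C; then 2, 0 °C → rt; aq. NH4Cl, 1 M HCl to pH 4
Reagents that add atoms: none
Why: In this crossed Claisen condensation (the C-acylation that also underlies the Baker–Venkataraman route to flavones) the phenoxide–enolate dianion of 3 should be acylated at carbon by ester 2, and the excess base holds the product as its unreactive diketonate so that the reaction stops at the 1,3-diketone.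

Step 3
Reactants: 4 1-(2-hydroxy-3,4,5,6-tetramethoxyphenyl)-3-{4-[tri(propan-2-yl)silyloxy]phenyl}propane-1,3-dione
Product: 6 2-hydroxy-5,6-dimethoxy-3-(3-oxo-3-{4-[tri(propan-2-yl)silyloxy]phenyl}propanoyl)cyclohexa-2,5-diene-1,4-dione, via acylquinone 5 (not isolated)
Conditions: PhI(OAc)2 (1.05 equiv), MeCN/H2O (3:1), 0 °C; then phosphate buffer pH 7.5, rt; acidified to pH 3, extraction
Reagents that add atoms: water, O
Why: The electron-rich phenol should be oxidised by the trivalent iodine reagent far faster than the diketone, water adds to a methoxy-bearing ring carbon and methanol is lost (oxidative demethylation of a methoxyphenol to a quinone), and in the buffer the methoxy group next to the acyl group, a doubly vinylogous methyl ester, is exchanged for hydroxide by addition–elimination to give the acidic hydroxyquinone as the thermodynamic sink, whether water first attacked para or ortho to the phenol; the two methoxy groups that survive are those of C7 and C8 of the target.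

Step 4
Reactants: 6 2-hydroxy-5,6-dimethoxy-3-(3-oxo-3-{4-[tri(propan-2-yl)silyloxy]phenyl}propanoyl)cyclohexa-2,5-diene-1,4-dione
Product: 7 rac-8,9-dimethoxy-2-{4-[tri(propan-2-yl)silyloxy]phenyl}-1-oxaspiro[4.5]deca-2,8-diene-4,6,7,10-tetrone
Conditions: PhI(OAc)2 (1.1 equiv), CH2Cl2/(CF3)2CHOH (4:1), −20 → 0 °C; volatiles and acetic acid removed by evaporation with toluene, used at once
Reagents that add atoms: none
Why: This is a dehydrogenative C–O coupling by a hypervalent iodine reagent at the α-carbon of a β-tricarbonyl compound, the same reactivity as oxidative phenol dearomatisation with an internal oxygen nucleophile: the acidic hydroxyquinone OH should exchange onto iodine, and the enol oxygen of the side-chain aryl ketone should attack the acyl-bearing ring carbon in a five-membered closure with loss of PhI, which forms the O1–C5 bond and the 3(2H)-furanone ring A; the spiro carbon is formed as a racemate, which step 5 makes irrelevant.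

Step 5
Reactants: 7 rac-8,9-dimethoxy-2-{4-[tri(propan-2-yl)silyloxy]phenyl}-1-oxaspiro[4.5]deca-2,8-diene-4,6,7,10-tetrone
Product: 9 methyl (5S,6R)-6-hydroxy-7,8-dimethoxy-4,9-dioxo-2-{4-[tri(propan-2-yl)silyloxy]phenyl}-1-oxaspiro[4.4]nona-2,7-diene-6-carboxylate, via ring-opened keto ester 8 (not isolated)
Conditions: MeOH (3 equiv), quinine-derived squaramide 3-{[3,5-bis(trifluoromethyl)phenyl]amino}-4-{[(8α,9S)-6′-methoxycinchonan-9-yl]amino}cyclobut-3-ene-1,2-dione (10 mol %; or its quinidine-derived pseudoenantiomer, whichever leads to the (5S,6R) series), toluene/CH2Cl2, 4 Å molecular sieves, −40 → −20 °C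
Reagents that add atoms: methanol, CO
Why: Proposed new method: methanol should add to C6 of 7, the only ring carbonyl that is not a vinylogous ester and one half of a vicinal dione, and the hemiketal, deprotonated by the quinuclidine nitrogen, should expel the spiro carbon as a resonance-stabilised 3-oxidofuran (retro-Claisen cleavage), which gives the Z-configured α-keto ester 8, a compound without a stereocentre, as its ion pair with the protonated chiral base; C5 of the furanolate then adds to the keto group of the α-keto ester, held by the squaramide N–H bonds, so that the net change is a benzilic ester ring contraction. The closest known reaction types are the base-mediated benzilic acid ring contraction of 2,2-disubstituted cyclohexene-1,3,4-triones (the first stage of the Hooker oxidation of 2-hydroxy-3-alkylnaphthoquinones) and the amine–squaramide-catalysed aldol addition of 3(2H)-furanones and other acidic carbonyl pronucleophiles to α-keto esters; new is their union in one enantioconvergent event on a racemic spirocycle. The carbocycle C5–C6–C7–C8–C9 closes by a 5-(enolexo)-exo-trig aldol addition with the Z double bond C7=C8, inherited from the six-membered ring, inside the new ring. Both stereocentres, C5 and C6, arise in this one C–C bond formation, so the racemic nature of 7 is without consequence, the absolute configuration is decided by the catalyst, and the relative configuration is expected from an open, metal-free transition state in which the developing C6 alkoxide points away from the furanolate oxygen on C4 and so ends on the face of O1, with the ester on the face of the C4 carbonyl, as (5S,6R) requires. The step needs site selectivity of the methanol addition (secured by the higher electrophilicity of the non-conjugated C6 carbonyl over the vinylogous ester carbonyls C10 and C4), retention of the Z geometry of 8 (secured by fast five-membered ring closure at low temperature) and a slow uncatalysed pathway (secured by the absence of any other base, the removal of acetic acid after step 4 and the low temperature).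

Step 6
Reactants: 9 methyl (5S,6R)-6-hydroxy-7,8-dimethoxy-4,9-dioxo-2-{4-[tri(propan-2-yl)silyloxy]phenyl}-1-oxaspiro[4.4]nona-2,7-diene-6-carboxylate
Product: 10 methyl (5S,6R)-6-hydroxy-2-(4-hydroxyphenyl)-7,8-dimethoxy-4,9-dioxo-1-oxaspiro[4.4]nona-2,7-diene-6-carboxylate
Conditions: Bu4NF (1.2 equiv), AcOH (1.5 equiv), THF, 0 °C
Reagents that add atoms: none
Why: Fluoride-mediated cleavage of the aryl silyl ether, with acetic acid as buffer so that the medium never turns basic and the tertiary β-hydroxy ketone is not opened by retro-aldol reaction; C5 and C6 are not touched.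

**Compound list**

1 | methyl 4-hydroxybenzoate | COC(=O)c1ccc(O)cc1 | starting material
2 | methyl 4-[tri(propan-2-yl)silyloxy]benzoate | COC(=O)c1ccc(O[Si](C(C)C)(C(C)C)C(C)C)cc1 | intermediate
3 | 1-(2-hydroxy-3,4,5,6-tetramethoxyphenyl)ethan-1-one | CC(=O)c1c(O)c(OC)c(OC)c(OC)c1OC | starting material
4 | 1-(2-hydroxy-3,4,5,6-tetramethoxyphenyl)-3-{4-[tri(propan-2-yl)silyloxy]phenyl}propane-1,3-dione | COc1c(O)c(C(=O)CC(=O)c2ccc(O[Si](C(C)C)(C(C)C)C(C)C)cc2)c(OC)c(OC)c1OC | intermediate
5 | 2,3,5-trimethoxy-6-(3-oxo-3-{4-[tri(propan-2-yl)silyloxy]phenyl}propanoyl)cyclohexa-2,5-diene-1,4-dione | COC1=C(OC)C(=O)C(C(=O)CC(=O)c2ccc(O[Si](C(C)C)(C(C)C)C(C)C)cc2)=C(OC)C1=O | intermediate (not isolated)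
6 | 2-hydroxy-5,6-dimethoxy-3-(3-oxo-3-{4-[tri(propan-2-yl)silyloxy]phenyl}propanoyl)cyclohexa-2,5-diene-1,4-dione | COC1=C(OC)C(=O)C(C(=O)CC(=O)c2ccc(O[Si](C(C)C)(C(C)C)C(C)C)cc2)=C(O)C1=O | intermediate
7 | rac-8,9-dimethoxy-2-{4-[tri(propan-2-yl)silyloxy]phenyl}-1-oxaspiro[4.5]deca-2,8-diene-4,6,7,10-tetrone | COC1=C(OC)C(=O)C2(OC(c3ccc(O[Si](C(C)C)(C(C)C)C(C)C)cc3)=CC2=O)C(=O)C1=O | intermediate
8 | methyl (3Z)-5-(3-hydroxy-5-{4-[tri(propan-2-yl)silyloxy]phenyl}furan-2-yl)-3,4-dimethoxy-2,5-dioxopent-3-enoate | COC(=O)C(=O)/C(OC)=C(OC)\C(=O)c1oc(-c2ccc(O[Si](C(C)C)(C(C)C)C(C)C)cc2)cc1O | intermediate (not isolated)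
9 | methyl (5S,6R)-6-hydroxy-7,8-dimethoxy-4,9-dioxo-2-{4-[tri(propan-2-yl)silyloxy]phenyl}-1-oxaspiro[4.4]nona-2,7-diene-6-carboxylate | COC(=O)[C@@]1(O)C(OC)=C(OC)C(=O)[C@]12OC(c1ccc(O[Si](C(C)C)(C(C)C)C(C)C)cc1)=CC2=O | intermediate
10 | methyl (5S,6R)-6-hydroxy-2-(4-hydroxyphenyl)-7,8-dimethoxy-4,9-dioxo-1-oxaspiro[4.4]nona-2,7-diene-6-carboxylate | COC(=O)[C@@]1(O)C(OC)=C(OC)C(=O)[C@]12OC(c1ccc(O)cc1)=CC2=O | target

**Count and risks**

Total step count: 6. Longest linear sequence: 6 steps (1 → 10).

Steps most likely to fail:

Step 5 (proposed new method). Ring contraction through an uncatalysed pathway or through a stereoretentive 1,2-shift that never opens the ring would give material of low enantiomeric purity. Closure of the aldol through a bridged transition state would give the C6 epimer. Ring opening at the vinylogous ester carbonyl C10 would lead to an open-chain ester that does not close. Which pseudoenantiomeric catalyst gives the (5S,6R) series would have to be found by trial and settled by the sign of rotation of 10. Fallback with known chemistry: from 7, the benzilic ester ring contraction would be run with NaOMe (5 mol %) in MeOH/CH2Cl2 at −40 °C to give rac-methyl (5S,6R)-6-hydroxy-7,8-dimethoxy-4,9-dioxo-2-{4-[tri(propan-2-yl)silyloxy]phenyl}-1-oxaspiro[4.4]nona-2,7-diene-6-carboxylate F1. The enantiomers would then be separated by preparative chromatography on an immobilised amylose tris(3,5-dimethylphenylcarbamate) phase, and the route is rejoined at 9.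

Step 4. The trivalent iodine reagent may engage the enol of the side-chain 1,3-diketone instead of the hydroxyquinone, so that the ring oxygen closes onto the side-chain carbon. Alternatively, 7 may take up water and contract to the carboxylic acid. Fallback: from 6, the acyl-bearing ring carbon would be hydroxylated with dimethyldioxirane in acetone at −40 °C to give 2-hydroxy-5,6-dimethoxy-2-(3-oxo-3-{4-[tri(propan-2-yl)silyloxy]phenyl}propanoyl)cyclohex-5-ene-1,3,4-trione F2. The tertiary hydroxy 1,3-diketone would then be cyclodehydrated with TsOH (5 mol %) and 4 Å molecular sieves in CH2Cl2, the standard closure of 3(2H)-furanones, which returns to 7.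

Step 3. Over-oxidation at the diketone methylene, or ring closure of quinone 5 by its own side-chain enol in place of hydrolysis, would give a mixture. Fallback: from 4, acid-catalysed cyclodehydration (TsOH, toluene, 80 °C) would give 5,6,7,8-tetramethoxy-2-{4-[tri(propan-2-yl)silyloxy]phenyl}-4H-chromen-4-one F3. Oxidative demethylation with (NH4)2Ce(NO3)6 in MeCN/H2O would give 6,7-dimethoxy-2-{4-[tri(propan-2-yl)silyloxy]phenyl}-4H-chromene-4,5,8-trione F4. Opening of the pyranone ring in aqueous MeCN buffered at pH 8–9 would then return to 6.

**Further compounds**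

F1 | step 5 | rac-methyl (5S,6R)-6-hydroxy-7,8-dimethoxy-4,9-dioxo-2-{4-[tri(propan-2-yl)silyloxy]phenyl}-1-oxaspiro[4.4]nona-2,7-diene-6-carboxylate | COC(=O)C1(O)C(OC)=C(OC)C(=O)C12OC(c1ccc(O[Si](C(C)C)(C(C)C)C(C)C)cc1)=CC2=O
F2 | step 4 | 2-hydroxy-5,6-dimethoxy-2-(3-oxo-3-{4-[tri(propan-2-yl)silyloxy]phenyl}propanoyl)cyclohex-5-ene-1,3,4-trione | COC1=C(OC)C(=O)C(O)(C(=O)CC(=O)c2ccc(O[Si](C(C)C)(C(C)C)C(C)C)cc2)C(=O)C1=O
F3 | step 3 | 5,6,7,8-tetramethoxy-2-{4-[tri(propan-2-yl)silyloxy]phenyl}-4H-chromen-4-one | COc1c(OC)c(OC)c2oc(-c3ccc(O[Si](C(C)C)(C(C)C)C(C)C)cc3)cc(=O)c2c1OC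
F4 | step 3 | 6,7-dimethoxy-2-{4-[tri(propan-2-yl)silyloxy]phenyl}-4H-chromene-4,5,8-trione | COC1=C(OC)C(=O)C2=C(C1=O)C(=O)C=C(c1ccc(O[Si](C(C)C)(C(C)C)C(C)C)cc1)O2
A1 | direct plan | 5-{4-[tri(propan-2-yl)silyloxy]phenyl}furan-3(2H)-one | O=C1COC(c2ccc(O[Si](C(C)C)(C(C)C)C(C)C)cc2)=C1
A2 | direct plan | 2-methoxy-1-(3-(triethylsilyloxy)-5-{4-[tri(propan-2-yl)silyloxy]phenyl}furan-2-yl)ethan-1-one | COCC(=O)c1oc(-c2ccc(O[Si](C(C)C)(C(C)C)C(C)C)cc2)cc1O[Si](CC)(CC)CC
A3 | direct plan | dimethyl 2-oxopropanedioate | COC(=O)C(=O)C(=O)OC
A4 | direct plan | rac-dimethyl 2-[2-(methoxyacetyl)-3-oxo-5-{4-[tri(propan-2-yl)silyloxy]phenyl}-2,3-dihydrofuran-2-yl]-2-(triethylsilyloxy)propanedioate | COCC(=O)C1(C(O[Si](CC)(CC)CC)(C(=O)OC)C(=O)OC)OC(c2ccc(O[Si](C(C)C)(C(C)C)C(C)C)cc2)=CC1=O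
A5 | direct plan | methyl (5S,6R)-7-hydroxy-8-methoxy-4,9-dioxo-6-(triethylsilyloxy)-2-{4-[tri(propan-2-yl)silyloxy]phenyl}-1-oxaspiro[4.4]nona-2,7-diene-6-carboxylate | COC(=O)[C@@]1(O[Si](CC)(CC)CC)C(O)=C(OC)C(=O)[C@]12OC(c1ccc(O[Si](C(C)C)(C(C)C)C(C)C)cc1)=CC2=O
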